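The numbers in the tables come from a simulation on assumed constants; scatter was added.

Compare two flasks at the same amount of product, not at the same minute, before reading an order off them; the first question below asks for it that way.

| setting | amber | teal | blue | grey | red |
|---|---|---|---|---|---|
| starting material | 0.800 M | 0.320 M | 0.800 M | 2.40 M | 2.40 M |
| coupling partner | 1.60 M | 1.12 M | 1.60 M | 1.60 M | 4.80 M |
| free catalyst | 0.0640 M | 0.0640 M | 0.130 M | 0.0640 M | 0.0640 M |
| time |  |  |  |  | 30 min |

| run | time / min | [product] / M |
|---|---|---|
| amber run | 2.3 | 0.005 |
| amber run | 6.9 | 0.058 |
| amber run | 13 | 0.137 |
| amber run | 21 | 0.250 |
| amber run | 30 | 0.344 |
| teal run | 2.3 | 0 |
| teal run | 6.9 | 0.008 |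
| teal run | 13 | 0.033 |
| teal run | 21 | 0.075 |
| teal run | 30 | 0.100 |
| blue run | 2.3 | 0.021 |
| blue run | 6.9 | 0.121 |
| blue run | 13 | 0.284 |
| blue run | 21 | 0.459 |
| blue run | 30 | 0.576 |
| grey run | 2.3 | 0.015 |
| grey run | 6.9 | 0.141 |
| grey run | 13 | 0.364 |
| grey run | 21 | 0.636 |
| grey run | 30 | 0.863 |

(each reading ± 0.006 M)

- apparent order in [starting material] of the starting rate, round the charge of the amber run (the rate where two percent of its starting material have turned into product) (one fixed amount of product, the same in the runs compared)
- apparent order in [coupling partner] of the starting rate, round the charge of the amber run (the rate where two percent of its starting material have turned into product)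
- the teal run starts with 0.480 M less of starting material and of coupling partner than the amber run, and with no product. Compared where both hold the same amount of starting material, once fifteen percent of what the teal run was charged with has turned into product, is the teal run faster, slower or alike (within a tenth)?
- product in the red run at 30 min, as a share of the starting material charged

- Overall: starting material + coupling partner -> product, with free catalyst as catalyst.
- Constant volume, constant temperature.
- "The second partner" is coupling partner.
- An order is taken over about fifteen percent of the charge, up and down.

The bench rule I would reach for takes two flasks differing in one charge and divides the log of their product ratio at one clock reading by the log of their charge ratio. For the grey run against the amber run at 6.9 min it gives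

order at a fixed clock = ln(2.43) / ln(3.00) = 0.809

That rule treats product as a straight line in time, and a ratio shows where this stops. From 2.3 min to 6.9 min the clock grows by a factor of 3.00, while the summed product of the amber and grey runs grows by 9.95, which is more than the clock factor. Both runs begin with a lag, an induction period. I therefore reckon

2.09 = ln(summed product factor) / ln(clock factor)

This number, the power of the clock in the early climb of product as read from the amber and grey runs, is the rise exponent.

Suppose product goes as starting material times time raised to the rise exponent. A richer flask then reaches a given amount of product sooner, and the rate at that mark goes as one over the time taken. So

order at a fixed amount of product = order at a fixed clock / rise exponent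

At 2.3 min the grey run over the amber run reads 3.00, the same as the charge ratio, though those readings lie near the scatter. I therefore put the order at a fixed clock at 1, and my own estimate of the order at fixed product is 0.478. One scatter more on the summed first readings would make it 0.565.

The forecast gives 0.85 for starting material (0.65 to 1.05), 1 for the coupling partner (0.6 to 1.5), slower for the teal run, and 73% for the red run (58% to 86%). Its ground for the first: “Tripling starting material therefore raises the rate about 2.4–2.6×, so its order is about 0.85.” That differs from my 0.478.

The simulation gives 0.56 for starting material, 1.0 for the coupling partner, slower for the teal run, and 82.1% for the red run.

    2 active catalyst ⇌ catalyst dimer, settled at all times (17.30 L mol⁻¹)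
    catalyst dimer + starting material + coupling partner → product + catalyst dimer (1.086 L² mol⁻² min⁻¹)
    free catalyst + coupling partner → active catalyst + coupling partner (0.1092 L mol⁻¹ min⁻¹)

Around the amber charge, the order in starting material comes out at 0.56, where one over the rise exponent gave 0.478. The slowness of the conversion of free catalyst into active catalyst lowers it: with that step made quick, the order is 1.0. I divide likewise for the blue run against the amber run, using the rise exponent 2.09 read from the amber and grey runs. With that step quick, the order in free catalyst is 1.3, which gives 0.631, and with the slow step that order is 0.75.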